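## The problem

Epoxypholamin B joins a trans-fused drim-7-ene (ring A = C1–C5 and C10, ring B = C5–C10) through one methylene, C11, to an epoxy enone ring: C1' is the quaternary oxirane carbon, C2' the oxirane CH, C3' the ketone, C4' the methyl-bearing carbon, C5' the alkene CH and C6' the carbinol. The decalin carries four contiguous stereocentres: C4 (quaternary, axial CH3, equatorial CH2OH = C18), C5, C10 (quaternary) and C9. They can be set in a chain of induction: C5 directs C10 (alkylation anti to the C5 substituent), C5 and C10 direct C4 (chair-like closure of ring A), and the axial C10 methyl directs C9. The three stereocentres of the enone ring are insulated from the decalin by C11, so the oxirane face needs an auxiliary or a reagent; C6' can then be set from the oxirane (hydroxyl trans to the oxirane oxygen). The γ-hydroxy epoxy enone tolerates neither strong base, nucleophiles nor strong acid, and the C7=C8 alkene can migrate or cyclise under protic acid, so the oxidised ring must be unveiled last and gently. Ring A is three bare methylenes and offers no handle of its own. The feature that opens the problem is the C4–C5 region: a ring carbon bearing one methyl and one oxygenated one-carbon arm is what reductive opening of a 2-methyloxiran-2-yl group leaves behind. Ring B, with its C8 methyl, C7=C8 alkene and an oxygen-bearing C9, is the carbon pattern of carvone, so C4 can be a radical that closes ring A.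

## Retrosynthesis

**Unveiling the epoxy enone (24 from 23, 22, 21).** The last cuts are the two C–O bonds of the oxirane and the C6'–H bond. Target 24 comes from ketal alcohol 23 by hydrolysis and desilylation, 23 from epoxy ketone 22 by hydride addition, and 22 from quinone monoketal 21 by nucleophilic epoxidation. A monoketal is preferred to a quinone because it leaves only C6' as a carbonyl and so decides which alkene is epoxidised and which carbon becomes the carbinol. Its C2-symmetric (2R,4R)-pentanediol ketal is the only stereocontrol element placed near C2'. The forward steps must deliver one oxirane face and then the trans hydroxyl.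

**C11–C1' (21 from 14 and 19).** Cutting the bond between the linker carbon and the enone ring gives diene 14 and iodo dienone 19, joined through borane 20 by hydroboration and B-alkyl Suzuki–Miyaura coupling. This cut is convergent, brings the six-membered ring in at its final oxidation level with the auxiliary attached, and sets C9 by hydroboration opposite the axial C10 methyl. Two neighbouring options were weighed. Forming C9–C11 by sigmatropic delivery of a benzylic carbon from a 7β-allylic ether would cost an enone transposition and a benzylic deoxygenation. Coupling an aryl halide and dearomatising afterwards would put Lewis-acid steps on the full alkene-bearing molecule; it is kept as a fallback.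

**The enone-ring fragment (19 from 17, 16, 15).** Ketal 19 comes from dimethyl ketal 17 by exchange with diol 18, 17 from iodophenol 16 by oxidative dearomatisation, and 16 from commercial phenol 15 by iodination. The para-methoxy group of 15 fixes where the ketal forms, and the hydroxyl fixes where iodine enters.

**C9=C11 (14 from 11 and 12).** Diene 14 is the methylenation product of enone 11 with the one-carbon reagent 12, through carbinol 13. The carvone carbonyl thus becomes the anchor of C11, with no transposition of the C7=C8 alkene. The forward reaction must add to a ketone flanked by a quaternary carbon and a substituted alkene.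

**Clearing ring A (11 from 9, 8, 7).** Enone 11 comes from acid 9 by reductive decarboxylation through thiohydroxamate ester 10. Acid 9 comes from ester 8, and 8 from hydroxy ester 7 by silylation. The C2 ester is the price of the radical acceptor and is removed at once, and the C18 hydroxyl is capped with the one protecting group carried to the end.

**Ring A, C3–C4 (7 from 6).** Cutting C3–C4 opens ring A to epoxide 6, in which C4 is an oxirane carbon and C1–C3 are a 2-(methoxycarbonyl)allyl group on C10. This is preferred to polar closures of ring A because it creates the quaternary C4 and its oxygenated arm in one step from an epimer mixture, without touching the enone. The forward reaction must close 6-endo and place CH2OH equatorial.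

**The carvone stage (6 from 5, 3, 1).** Epoxide 6 comes from triene 5 by peracid oxidation, 5 from 6-methylcarvone 3 and bromide 4, and 3 from (R)-carvone 1 and iodomethane 2. Carvone supplies C5 with the right absolute configuration, and the order methyl-then-allyl places the three-carbon arm anti to the isopropenyl group, which is the trans ring fusion.

## Roads not taken

**Alternative 1:** The cut is the central C5–C10 bond, which opens both carbocycles to ten-membered dienone A1 (C5=C6–C7 enone, exocyclic methylene on C10, the C4, C8 and C9 substituents and the arene in place). Fe(acac)3 and PhSiH3 would transfer a hydrogen atom to the methylene, and the tertiary C10 radical would add across the ring to C5 to give decalone A2.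
- Merits: two rings, the quaternary C10 and the ring fusion arise in one step; the arene is already attached; the C7 ketone is a handle for the C7=C8 alkene.
- Weak points: A1 needs a macrocyclisation and an open-chain synthesis of the quaternary C4. The C5/C10 fusion and its relation to C4 depend on medium-ring conformations that are hard to predict. C8 is epimerisable, and turning the C7 ketone into the C7=C8 alkene needs a regiocontrolled elimination.
- Comparison: this road gains more complexity per step and is more convergent toward the arene. The chosen plan sets against it that C5 and C10 come from carvone by a precedented alkylation, that key precursor 6 is three steps from commercial material, and that only C4 is left to the radical step.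

**Alternative 2:** The cut is the oxirane itself. tert-Butyl hydroperoxide and DBU would epoxidise the C1'=C2' alkene of chiral quinone monoketal A3 to epoxy ketone A4 under control of the (2R,4R)-pentanediol ketal.
- Merits: it addresses the one stereochemical relationship the terpenoid cannot control, and the monoketal settles the regiochemistry.
- Weak points: it is an endgame tactic, not a plan for the skeleton. It leaves open how a C18-oxygenated drimane is obtained; from a sclareolide-type chiral pool, one of two geminal methyls would need late C–H oxidation. The level and sense of induction of the auxiliary rest on a conformational model.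
- Comparison: within its own scope this road is as good as the chosen one. A3 and A4 are identical with 21 and 22, and the tactic is adopted as step 13. What the chosen plan adds is the carvone-based construction of ring A with C18 already oxygenated.

**Alternative 3:** The cut is the C4'=C5' alkene. The second-generation Grubbs catalyst (H2IMes)(PCy3)Cl2Ru=CHPh would join the vinyl group on C6' and the isopropenyl ketone at C3' of open-chain epoxide A5, with loss of ethylene, to give the bis-silyl ether A6 of the target.
- Merits: the oxirane and the carbinol are set by Sharpless epoxidation and acyclic control of known absolute sense, independent of the decalin; there is no dearomatisation and no regiochemical question; only desilylation remains.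
- Weak points: A5 needs a long linear build-up on C11 (a trisubstituted allylic alcohol of defined geometry, a vinyl carbinol, an isopropenyl ketone). The metathesis must engage an electron-poor 1,1-disubstituted alkene next to an epoxy ketone, and the isopropenyl ketone is prone to conjugate addition.
- Comparison: this road is better in the certainty of the oxirane configuration. The chosen plan sets against it step economy: all six ring carbons and both oxygens arrive in one coupling from a fragment three steps from a commercial phenol. Because the decalin is enantiopure, a minor oxirane epimer is a separable diastereomer.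

Key step: step 4

Remark on the chemistry: 3 (C10), 6 (C4), 7–10 (C2) and 13 (C9) are handled as epimer mixtures at a centre that a later step erases or makes converge. Names and SMILES show the major or drawn epimer, and the numbering of the first section (C18 = oxygenated carbon on C4) is used in all names.

Step 1
Reactants: 1 (R)-(−)-carvone; 2 iodomethane
Product: 3 (5R,6S)-6-methylcarvone (trans; the cis epimer is carried along)
Conditions: LiN(i-Pr)2, THF, −78 °C; then MeI, −78 → −20 °C
Reagents that add atoms: iodomethane, CI
Why: Kinetic deprotonation by the lithium amide occurs at the α' methylene (future C10) to give the cross-conjugated enolate, which is methylated mainly anti to the isopropenyl group; the new centre is erased by the enolisation of step 2, so the mixture is used as such (kinetic enolate alkylation).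

Step 2
Reactants: 3 (5R,6S)-6-methylcarvone; 4 methyl 2-(bromomethyl)acrylate
Product: 5 methyl 2-{[1,3-dimethyl-2-oxo-6-(prop-1-en-2-yl)cyclohex-3-en-1-yl]methyl}acrylate (ester-bearing CH2 trans and ring C1 methyl cis to the isopropenyl group)
Conditions: LiN(i-Pr)2, THF, DMPU, −78 °C; then 4, −78 → −40 °C
Reagents that add atoms: methyl 2-(bromomethyl)acrylate, C=C(CBr)C(=O)OC
Why: The tetrasubstituted lithium enolate is alkylated by the allylic bromide (direct or addition–elimination path, same product) on the face away from the neighbouring isopropenyl group; this 1,2-induction sets the quaternary C10 with the three-carbon arm trans to the future C4, as the trans ring fusion requires (diastereoselective enolate alkylation).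

Step 3
Reactants: 5 dialkylated carvone
Product: 6 methyl 2-{[1,3-dimethyl-6-(2-methyloxiran-2-yl)-2-oxocyclohex-3-en-1-yl]methyl}acrylate (both C4 epimers)
Conditions: m-CPBA, NaHCO3, CH2Cl2, 0 °C
Reagents that add atoms: m-chloroperoxybenzoic acid, OOC(=O)c1cccc(Cl)c1
Why: Prilezhaev epoxidation; the electrophilic peracid takes the only electron-rich alkene and leaves the enone and acrylate alkenes, and no facial control is needed because C4 becomes planar in step 4.

Step 4
Reactants: 6 side-chain epoxide (both C4 epimers)
Product: 7 methyl 18-hydroxy-9-oxo-11-nordrim-7-ene-2α-carboxylate (4β-CH3, 4α-CH2OH, 5α-H, 10β-CH3; equatorial ester drawn, 2β epimer carried along)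
Conditions: Cp2TiCl2 (20 mol %), Zn dust, 2,4,6-collidine·HCl, THF, rt, slow addition of 6
Reagents that add atoms: none
Why: Cp2TiCl (trivalent titanium, formed in the flask from Cp2TiCl2 and Zn) binds the oxirane and transfers one electron, and the C–O bond at the more substituted carbon breaks to give a planar tertiary β-titanoxy radical at C4, so both epimers of 6 converge. This nucleophilic radical adds to the unsubstituted acrylate terminus C3 and closes ring A in the 6-endo-trig mode, the 5-exo path being disfavoured because it would attack the substituted, polarity-mismatched α-carbon; a second Cp2TiCl reduces the α-ester radical to a titanium enolate, and collidinium chloride protonates the enolate and the Ti–O bond and returns Cp2TiCl2 to the cycle. The closest known reaction type is the titanocene-mediated reductive epoxide opening with radical cyclisation onto an α,β-unsaturated ester. C4 is set in a chair-like transition state made possible by the trans arms on C5 and C10, both equatorial on ring B: the small methyl takes the position syn-axial to the C10 methyl and the bulky titanoxymethyl group the equatorial one, which should give 4β-CH3 and 4α-CH2OH. The ring fusion is not at stake because C5 and C10 are fixed beforehand, and C2 arises by enolate protonation, is of no consequence and vanishes in step 7. The step needs epoxide opening to outrun reduction of the enone and needs cyclisation to outrun reduction of the tertiary radical; the high affinity of Cp2TiCl for oxiranes, its slow reaction with hindered tertiary radicals and with this hindered conjugated ketone, and its low stationary concentration under catalytic turnover should secure both.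

Step 5
Reactants: 7 hydroxy enone ester
Product: 8 methyl 18-(tert-butyldimethylsilyloxy)-9-oxo-11-nordrim-7-ene-2α-carboxylate
Conditions: TBSCl, imidazole, DMF, rt
Reagents that add atoms: tert-butyldimethylsilyl chloride, CC(C)(C)[Si](C)(C)Cl
Why: Standard silylation of the neopentyl-type primary alcohol; the ether must survive base, radical, organometallic and hydride steps and is removed in the final acid step.

Step 6
Reactants: 8 silyl ether ester
Product: 9 18-(tert-butyldimethylsilyloxy)-9-oxo-11-nordrim-7-ene-2α-carboxylic acid
Conditions: LiOH, THF/MeOH/H2O, rt; then dil. HCl to pH 3, 0 °C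
Reagents that add atoms: lithium hydroxide, [Li+].[OH-]
Why: Saponification of an unhindered secondary methyl ester; the enone has no α'-hydrogen, the silyl ether is stable to hydroxide, and epimerisation at C2 is irrelevant.

Step 7
Reactants: 9 carboxylic acid
Product: 11 18-(tert-butyldimethylsilyloxy)-11-nordrim-7-en-9-one, via Barton ester 10 (not isolated)
Conditions: N-hydroxypyridine-2-thione, DCC, DMAP (cat.), CH2Cl2, rt, dark; then t-BuSH, hν (visible), rt
Reagents that add atoms: none
Why: Barton reductive decarboxylation: the thiohydroxamate ester fragments under light to the secondary C2 radical, which takes hydrogen from the thiol faster than it can reach the distant enone; the activating group of the radical acceptor is thereby removed and C2 becomes CH2.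

Step 8
Reactants: 11 enone; 12 (trimethylsilyl)methyllithium
Product: 14 18-(tert-butyldimethylsilyloxy)drima-7,9(11)-diene, via β-silyl carbinol 13 (not isolated)
Conditions: Me3SiCH2Li, CeCl3, THF, −78 → 0 °C; aq. NH4Cl; then KH, THF, 0 °C → rt
Reagents that add atoms: (trimethylsilyl)methyllithium, [Li]C[Si](C)(C)C
Why: Peterson olefination: the organocerium reagent adds 1,2 to the hindered, γ-enolisable enone without deprotonating it, and the potassium alkoxide of the β-silyl carbinol eliminates Me3SiOK to give the exocyclic C9=C11 alkene, which installs C11; the silyl ether is inert to the basic elimination.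

Step 9
Reactants: 15 4-methoxy-3-methylphenol
Product: 16 2-iodo-4-methoxy-5-methylphenol
Conditions: NIS, TsOH (cat.), MeCN, 0 °C
Reagents that add atoms: N-iodosuccinimide, IN1C(=O)CCC1=O
Why: Electrophilic aromatic iodination directed by the free hydroxyl: the para position is blocked by OMe, and of the two ortho positions the one para to the methyl group is open while the other is flanked by OH and CH3.

Step 10
Reactants: 16 iodophenol
Product: 17 2-iodo-4,4-dimethoxy-5-methylcyclohexa-2,5-dien-1-one
Conditions: PhI(OAc)2, MeOH, 0 °C
Reagents that add atoms: methanol, CO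
Why: Oxidative dearomatisation of a para-methoxyphenol: methanol adds at the methoxy-bearing carbon of the aryloxy-iodane intermediate, so the ketal forms at C3' and the free carbonyl at C6' without ambiguity; the aryl iodide is not oxidised.

Step 11
Reactants: 17 dimethyl ketal; 18 (2R,4R)-pentane-2,4-diol
Product: 19 (2R,4R)-10-iodo-2,4,7-trimethyl-1,5-dioxaspiro[5.5]undeca-7,10-dien-9-one
Conditions: 18 (3 equiv), BF3·OEt2 (0.3 equiv), DME, 0 °C → rt
Reagents that add atoms: (2R,4R)-pentane-2,4-diol, C[C@@H](O)C[C@@H](C)O
Why: Lewis-acid-catalysed trans-ketalisation of a quinone monoketal, driven by formation of the cyclic ketal with loss of two methanol; because the diol is C2-symmetric the spiro carbon is not a stereocentre.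

Step 12
Reactants: 14 diene; 19 iodo dienone ketal
Product: 21 (2R,4R)-10-[18-(tert-butyldimethylsilyloxy)drim-7-en-11-yl]-2,4,7-trimethyl-1,5-dioxaspiro[5.5]undeca-7,10-dien-9-one, via B-alkyl-9-BBN borane 20 (not isolated)
Conditions: 9-BBN, THF, 0 °C → rt; then 19, PdCl2(dppf) (5 mol %), AsPh3, Cs2CO3, DMF/THF/H2O, rt
Reagents that add atoms: compound 19, O=C1C=C(C)C2(O[C@H](C)C[C@@H](C)O2)C=C1I
Why: 9-BBN adds to the less hindered exocyclic alkene of the diene with boron on C11 and hydrogen on C9 from the α face, opposite the axial C10 methyl, which sets C9 (9α-H, equatorial C11). The B-alkyl Suzuki–Miyaura coupling of the borane with the α-iodo enone then forms C11–C1' at room temperature, where the C7=C8 alkene, the silyl ether and the ketal are inert.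

Step 13
Reactants: 21 quinone monoketal
Product: 22 C1',C2'-epoxide of 21 (oxirane configured as in the target)
Conditions: t-BuOOH, DBU, CH2Cl2, 0 °C
Reagents that add atoms: tert-butyl hydroperoxide, CC(C)(C)OO
Why: Nucleophilic (Weitz–Scheffer) epoxidation: the peroxide anion adds to C2', the only unsubstituted β-carbon of the cross-conjugated dienone (C4' carries a methyl), and the enolate closes onto oxygen, so only C1'=C2' reacts. In the dioxane chair that avoids a clash between its axial methyl and the C4' methyl, the axial methyl of the (2R,4R)-ketal lies over one face of C2', and attack on the open face should give the oxirane of the target; the remote drimane centres are not expected to interfere.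

Step 14
Reactants: 22 epoxy ketone
Product: 23 C6' alcohol of 22 (hydroxyl trans to the oxirane oxygen)
Conditions: i-Bu2AlH, THF, −78 °C; aq. KNaC4H4O6 work-up
Reagents that add atoms: none
Why: 1,2-Reduction of the epoxy enone: hydride should reach C6' from the oxirane face, which is the face where aluminium is held by the oxirane oxygen and the one not blocked by the C11 substituent on the adjacent quaternary C1', so the hydroxyl ends trans to the oxirane oxygen.

Step 15
Reactants: 23 ketal alcohol
Product: 24 epoxypholamin B
Conditions: 48% aq. HF, MeCN, 0 °C → rt
Reagents that add atoms: water, O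
Why: Aqueous HF cleaves the primary silyl ether and hydrolyses the allylic ketal in one operation, the carbonyl oxygen coming from water; the conditions are mild for the epoxy alcohol and the C7=C8 alkene, and no stereocentre is touched.

## Compound list

1 | (R)-(−)-carvone | CC(=C)[C@@H]1CC=C(C)C(=O)C1 | starting material
2 | iodomethane | CI | starting material
3 | (5R,6S)-2,6-dimethyl-5-(prop-1-en-2-yl)cyclohex-2-en-1-one (trans-6-methylcarvone; cis epimer carried along) | CC(=C)[C@@H]1CC=C(C)C(=O)[C@H]1C | intermediate
4 | methyl 2-(bromomethyl)acrylate | C=C(CBr)C(=O)OC | starting material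
5 | methyl 2-{[1,3-dimethyl-2-oxo-6-(prop-1-en-2-yl)cyclohex-3-en-1-yl]methyl}acrylate (CH2 arm trans, ring methyl cis to isopropenyl) | O=C1C(C)=CC[C@@H](C(C)=C)[C@]1(C)CC(=C)C(=O)OC | intermediate
6 | methyl 2-{[1,3-dimethyl-6-(2-methyloxiran-2-yl)-2-oxocyclohex-3-en-1-yl]methyl}acrylate (both C4 epimers) | O=C1C(C)=CC[C@@H](C2(C)CO2)[C@]1(C)CC(=C)C(=O)OC | intermediate
7 | methyl 18-hydroxy-9-oxo-11-nordrim-7-ene-2α-carboxylate (2β epimer carried along) | O=C1C(C)=CC[C@H]2[C@](C)(CO)C[C@H](C(=O)OC)C[C@]12C | intermediate
8 | methyl 18-(tert-butyldimethylsilyloxy)-9-oxo-11-nordrim-7-ene-2α-carboxylate | O=C1C(C)=CC[C@H]2[C@](C)(CO[Si](C)(C)C(C)(C)C)C[C@H](C(=O)OC)C[C@]12C | intermediate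
9 | 18-(tert-butyldimethylsilyloxy)-9-oxo-11-nordrim-7-ene-2α-carboxylic acid | O=C1C(C)=CC[C@H]2[C@](C)(CO[Si](C)(C)C(C)(C)C)C[C@H](C(=O)O)C[C@]12C | intermediate
10 | 2-thioxopyridin-1(2H)-yl ester of 9 (Barton ester, not isolated) | O=C1C(C)=CC[C@H]2[C@](C)(CO[Si](C)(C)C(C)(C)C)C[C@H](C(=O)ON3C=CC=CC3=S)C[C@]12C | intermediate
11 | 18-(tert-butyldimethylsilyloxy)-11-nordrim-7-en-9-one | O=C1C(C)=CC[C@H]2[C@](C)(CO[Si](C)(C)C(C)(C)C)CCC[C@]12C | intermediate
12 | (trimethylsilyl)methyllithium | [Li]C[Si](C)(C)C | starting material
13 | 18-(tert-butyldimethylsilyloxy)-11-(trimethylsilyl)drim-7-en-9β-ol (9α-CH2SiMe3 drawn, not isolated) | C[Si](C)(C)C[C@]1(O)C(C)=CC[C@H]2[C@](C)(CO[Si](C)(C)C(C)(C)C)CCC[C@]12C | intermediate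
14 | 18-(tert-butyldimethylsilyloxy)drima-7,9(11)-diene | C=C1C(C)=CC[C@H]2[C@](C)(CO[Si](C)(C)C(C)(C)C)CCC[C@]12C | intermediate
15 | 4-methoxy-3-methylphenol | COc1ccc(O)cc1C | starting material
16 | 2-iodo-4-methoxy-5-methylphenol | COc1cc(I)c(O)cc1C | intermediate
17 | 2-iodo-4,4-dimethoxy-5-methylcyclohexa-2,5-dien-1-one | COC1(OC)C=C(I)C(=O)C=C1C | intermediate
18 | (2R,4R)-pentane-2,4-diol | C[C@@H](O)C[C@@H](C)O | starting material
19 | (2R,4R)-10-iodo-2,4,7-trimethyl-1,5-dioxaspiro[5.5]undeca-7,10-dien-9-one | O=C1C=C(C)C2(O[C@H](C)C[C@@H](C)O2)C=C1I | intermediate
20 | 9-[18-(tert-butyldimethylsilyloxy)drim-7-en-11-yl]-9-borabicyclo[3.3.1]nonane (9α-H, not isolated) | C(B1C2CCCC1CCC2)[C@H]3C(C)=CC[C@H]4[C@](C)(CO[Si](C)(C)C(C)(C)C)CCC[C@]34C | intermediate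
21 | (2R,4R)-10-[18-(tert-butyldimethylsilyloxy)drim-7-en-11-yl]-2,4,7-trimethyl-1,5-dioxaspiro[5.5]undeca-7,10-dien-9-one | CC1=CC(=O)C(C[C@H]2C(C)=CC[C@H]3[C@](C)(CO[Si](C)(C)C(C)(C)C)CCC[C@]23C)=CC14O[C@H](C)C[C@@H](C)O4 | intermediate
22 | C1',C2'-epoxide of 21 (C6' ketone, C3' ketal, oxirane as in the target) | CC1=CC(=O)[C@]2(C[C@H]3C(C)=CC[C@H]4[C@](C)(CO[Si](C)(C)C(C)(C)C)CCC[C@]34C)O[C@@H]2C15O[C@H](C)C[C@@H](C)O5 | intermediate
23 | C6' alcohol of 22 (OH trans to the oxirane oxygen; 18-O-TBS, C3' pentanediol ketal) | CC1=C[C@@H](O)[C@]2(C[C@H]3C(C)=CC[C@H]4[C@](C)(CO[Si](C)(C)C(C)(C)C)CCC[C@]34C)O[C@@H]2C15O[C@H](C)C[C@@H](C)O5 | intermediate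
24 | epoxypholamin B | CC1=C[C@@H](O)[C@]2(C[C@H]3C(C)=CC[C@H]4[C@](C)(CO)CCC[C@]34C)O[C@@H]2C1=O | target

## Step count and least certain steps

Total: 15 steps. Longest linear sequence: 12 steps (steps 1–8 and 12–15 from 1). The branch to 19 takes 3 steps (9–11).

**Step 4 (key step).** Two processes threaten it. One is single-electron reduction of the conjugated ketone, or of the tertiary radical before it cyclises (leading to elimination or simple reduction without ring closure). The other is poor discrimination between CH3 and CH2OTi in the chair transition state, which would erode the C4 ratio. The fallback changes how the radical is made. It sets out from 5: allylic oxidation of the isopropenyl methyl (SeO2, t-BuOOH) should give methyl 2-{[6-(3-hydroxyprop-1-en-2-yl)-1,3-dimethyl-2-oxocyclohex-3-en-1-yl]methyl}acrylate F1, and silylation (TBSCl, imidazole) its silyl ether F2. Hydrogen-atom transfer from an iron hydride (Fe(acac)3, PhSiH3, EtOH, 60 °C) to the 1,1-disubstituted alkene of F2 generates the same C4 radical, now carrying CH2OTBS, which closes ring A 6-endo onto the acrylate. The route is rejoined at 8.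

**Step 12.** Transmetalation of the β-branched alkylborane may be slow. The iodo dienone could then be degraded by aqueous base (conjugate addition, loss of iodide), or the alkylpalladium could undergo β-hydride elimination. The fallback attaches an arene and dearomatises afterwards; it sets out from 14 and 16. Silylation of 16 gives tert-butyl(2-iodo-4-methoxy-5-methylphenoxy)dimethylsilane F3. Hydroboration of 14 and coupling with F3 (PdCl2(dppf), Cs2CO3) gives the aryl silyl ether of 11-aryl-18-silyloxydrim-7-ene F4, and K2CO3 in MeOH frees the phenol F5. PhI(OAc)2 in MeOH gives the dimethyl ketal dienone F6, and exchange with 18 (BF3·OEt2, DME) rejoins the route at 21.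

**Step 13.** Facial discrimination may be poor if the dioxane populates twist conformers or the drimane interferes, or the sense of induction may be opposite to the model. The fallback replaces auxiliary control by catalyst control; it sets out from 14 and 17. Coupling of borane 20 with 17 under the conditions of step 12 gives the dimethyl ketal dienone F6. Epoxidation under chiral phase-transfer catalysis (N-benzylcinchonidinium chloride or its cinchoninium pseudoenantiomer, t-BuOOH, NaOH, toluene) gives the dimethyl ketal epoxy ketone F7. Reduction with i-Bu2AlH gives the dimethyl ketal alcohol F8, and aqueous HF in MeCN rejoins the route at 24.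

**Step 14.** Hydride may attack from the face opposite the oxirane if coordination to aluminium is weak, which would give the cis epoxy alcohol. The fallback inverts the carbinol; it sets out from 22. The cis alcohol F9 is subjected to a Mitsunobu reaction (4-nitrobenzoic acid, PPh3, DIAD) to give the inverted 4-nitrobenzoate F10, and methanolysis (K2CO3, MeOH) rejoins the route at 23.

**Step 15.** Hydrolysis of the cyclic ketal next to the oxirane may be slow, and long exposure to acid invites oxirane opening or protonation of the C7=C8 alkene. The fallback separates the two deprotections and replaces hydrolysis by ketal exchange; it sets out from 23. Buffered HF·pyridine in THF removes the silyl group to give the diol ketal F11. Exchange into acetone with pyridinium p-toluenesulfonate then transfers the diol to acetone and rejoins the route at 24.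

## Further compounds

F1 | step 4 | methyl 2-{[6-(3-hydroxyprop-1-en-2-yl)-1,3-dimethyl-2-oxocyclohex-3-en-1-yl]methyl}acrylate | O=C1C(C)=CC[C@@H](C(=C)CO)[C@]1(C)CC(=C)C(=O)OC
F2 | step 4 | tert-butyldimethylsilyl ether of F1 | O=C1C(C)=CC[C@@H](C(=C)CO[Si](C)(C)C(C)(C)C)[C@]1(C)CC(=C)C(=O)OC
F3 | step 12 | tert-butyl(2-iodo-4-methoxy-5-methylphenoxy)dimethylsilane | COc1cc(I)c(O[Si](C)(C)C(C)(C)C)cc1C
F4 | step 12 | 11-[2-(tert-butyldimethylsilyloxy)-5-methoxy-4-methylphenyl]-18-(tert-butyldimethylsilyloxy)drim-7-ene | COc1cc(C[C@H]2C(C)=CC[C@H]3[C@](C)(CO[Si](C)(C)C(C)(C)C)CCC[C@]23C)c(O[Si](C)(C)C(C)(C)C)cc1C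
F5 | step 12 | 2-{[18-(tert-butyldimethylsilyloxy)drim-7-en-11-yl]}-4-methoxy-5-methylphenol | COc1cc(C[C@H]2C(C)=CC[C@H]3[C@](C)(CO[Si](C)(C)C(C)(C)C)CCC[C@]23C)c(O)cc1C
F6 | step 12 | 2-[18-(tert-butyldimethylsilyloxy)drim-7-en-11-yl]-4,4-dimethoxy-5-methylcyclohexa-2,5-dien-1-one | COC1(OC)C=C(C[C@H]2C(C)=CC[C@H]3[C@](C)(CO[Si](C)(C)C(C)(C)C)CCC[C@]23C)C(=O)C=C1C
F7 | step 13 | C1',C2'-epoxide of F6 (oxirane as in the target) | CC1=CC(=O)[C@]2(C[C@H]3C(C)=CC[C@H]4[C@](C)(CO[Si](C)(C)C(C)(C)C)CCC[C@]34C)O[C@@H]2C1(OC)OC
F8 | step 13 | C6' alcohol of F7 (OH trans to the oxirane oxygen) | CC1=C[C@@H](O)[C@]2(C[C@H]3C(C)=CC[C@H]4[C@](C)(CO[Si](C)(C)C(C)(C)C)CCC[C@]34C)O[C@@H]2C1(OC)OC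
F9 | step 14 | C6' epimer of 23 (OH cis to the oxirane oxygen) | CC1=C[C@H](O)[C@]2(C[C@H]3C(C)=CC[C@H]4[C@](C)(CO[Si](C)(C)C(C)(C)C)CCC[C@]34C)O[C@@H]2C15O[C@H](C)C[C@@H](C)O5
F10 | step 14 | 4-nitrobenzoate of 23 | CC1=C[C@@H](OC(=O)c6ccc(cc6)[N+](=O)[O-])[C@]2(C[C@H]3C(C)=CC[C@H]4[C@](C)(CO[Si](C)(C)C(C)(C)C)CCC[C@]34C)O[C@@H]2C15O[C@H](C)C[C@@H](C)O5
F11 | step 15 | 18-hydroxy analogue of 23 (C3' pentanediol ketal retained) | CC1=C[C@@H](O)[C@]2(C[C@H]3C(C)=CC[C@H]4[C@](C)(CO)CCC[C@]34C)O[C@@H]2C15O[C@H](C)C[C@@H](C)O5
A1 | alternative 1 | ten-membered dienone: C5=C6–C7 enone, exocyclic methylene on C10, C4 with CH3 and CH2OTBS, C8 methyl, C9 arylmethyl | COCOc1cc(C)c(OC)cc1C[C@H]2[C@H](C)C(=O)/C=C/[C@](C)(CO[Si](C)(C)C(C)(C)C)CCCC2=C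
A2 | alternative 1 | 11-aryl-18-silyloxydriman-7-one | COCOc1cc(C)c(OC)cc1C[C@H]2[C@H](C)C(=O)C[C@H]3[C@](C)(CO[Si](C)(C)C(C)(C)C)CCC[C@]23C
A3 | alternative 2 | quinone monoketal of (2R,4R)-pentane-2,4-diol (identical with 21) | CC1=CC(=O)C(C[C@H]2C(C)=CC[C@H]3[C@](C)(CO[Si](C)(C)C(C)(C)C)CCC[C@]23C)=CC14O[C@H](C)C[C@@H](C)O4
A4 | alternative 2 | C1',C2'-epoxy quinone monoketal (identical with 22) | CC1=CC(=O)[C@]2(C[C@H]3C(C)=CC[C@H]4[C@](C)(CO[Si](C)(C)C(C)(C)C)CCC[C@]34C)O[C@@H]2C15O[C@H](C)C[C@@H](C)O5
A5 | alternative 3 | open-chain epoxide with vinyl carbinol (triethylsilyl ether) at C6' and isopropenyl ketone at C3' | C=C[C@@H](O[Si](CC)(CC)CC)[C@]1(C[C@H]2C(C)=CC[C@H]3[C@](C)(CO[Si](C)(C)C(C)(C)C)CCC[C@]23C)O[C@@H]1C(=O)C(C)=C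
A6 | alternative 3 | bis-silyl ether of epoxypholamin B | CC1=C[C@@H](O[Si](CC)(CC)CC)[C@]2(C[C@H]3C(C)=CC[C@H]4[C@](C)(CO[Si](C)(C)C(C)(C)C)CCC[C@]34C)O[C@@H]2C1=O
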